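**Retrosynthetic overview**
1. The C8 angelate goes on last, onto hydroxy lactone 21 (O2 and O9 are already acetates).
2. Key disconnection C7–C8: the β-carbon of a 3-(bromomethyl)butenolide is made nucleophilic by CrCl2 (a latent homoenolate, d3 donor) and closes the ten-membered ring onto the C8 aldehyde, creating the exo-methylene, C7 and C8 at once.
3. The butenolide is made first, by ring-closing metathesis of the 2-(bromomethyl)acrylate of C6 carbinol 14; C6 comes from asymmetric vinylation of enal 13.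
4. C2–C3 and the E C4=C5 alkene come from a vinylogous Mukaiyama aldol of Z-enal 8 with the prenal dienol ether 10; the Z C1=C10 alkene comes from cuprate syn-addition to an ynoate.
5. C9 comes from (S)-glyceraldehyde acetonide plus methyl propiolate; the acetonide is later cut with H5IO6 to unmask C8=O. Ring order: lactone, then carbocycle.

Assumption: locants C1–C15 follow germacrane numbering of the target (lactone C12(=O)–O–C6; esters on O2, O8, O9), and where a chiral ligand is named, the antipode that gives the configuration drawn in the SMILES is meant.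

**Step 1**
Reactants: 1 (4S)-2,2-dimethyl-1,3-dioxolane-4-carbaldehyde; 2 methyl prop-2-ynoate
Product: 4 methyl (4R)-4-[(4S)-2,2-dimethyl-1,3-dioxolan-4-yl]-4-hydroxybut-2-ynoate, via zinc acetylide 3 (not isolated)
Conditions: Me2Zn, (R,R)-ProPhenol (20 mol%), Ph3PO (40 mol%), toluene, 0 °C
Reagents that add atoms: none
Why: Catalytic asymmetric alkynylation (zinc alkynylide addition) in which catalyst control and Felkin–Anh induction coincide for Re-face attack, setting C9 as (4R), anti to the dioxolane oxygen.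

**Step 2**
Reactants: 4 propargylic alcohol
Product: 5 methyl (4R)-4-[(tert-butyldimethylsilyl)oxy]-4-[(4S)-2,2-dimethyl-1,3-dioxolan-4-yl]but-2-ynoate
Conditions: TBSCl, imidazole, DMF, rt
Reagents that add atoms: tert-butyldimethylsilyl chloride, CC(C)(C)[Si](C)(C)Cl
Why: Imidazole-promoted silylation, needed so that the next step gives an open-chain Z-enoate and not a butenolide.

**Step 3**
Reactants: 5 silyloxy ynoate
Product: 6 methyl (2Z,4R)-4-[(tert-butyldimethylsilyl)oxy]-4-[(4S)-2,2-dimethyl-1,3-dioxolan-4-yl]-3-methylbut-2-enoate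
Conditions: CuI, MeLi (Me2CuLi), THF, −78 °C; MeOH then aq NH4Cl at −78 °C
Reagents that add atoms: lithium dimethylcuprate, [Li+].C[Cu-]C
Why: Syn-carbocupration of the ynoate by the Gilman reagent followed by cold protonation puts the new methyl cis to hydrogen, which fixes the Z C1=C10 double bond.

**Step 4**
Reactants: 6 Z-enoate
Product: 7 (2Z,4R)-4-[(tert-butyldimethylsilyl)oxy]-4-[(4S)-2,2-dimethyl-1,3-dioxolan-4-yl]-3-methylbut-2-en-1-ol
Conditions: i-Bu2AlH (DIBAL-H, 2.5 equiv), CH2Cl2, −78 °C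
Reagents that add atoms: none
Why: Hydride 1,2-reduction of the enoate to the allylic alcohol; silyl ether, acetonide and alkene geometry are untouched at −78 °C.

**Step 5**
Reactants: 7 Z-allylic alcohol
Product: 8 (2Z,4R)-4-[(tert-butyldimethylsilyl)oxy]-4-[(4S)-2,2-dimethyl-1,3-dioxolan-4-yl]-3-methylbut-2-enal
Conditions: Dess–Martin periodinane, NaHCO3, CH2Cl2, 0 °C
Reagents that add atoms: none
Why: Buffered Dess–Martin oxidation gives the Z-enal without Z/E isomerisation.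

**Step 6**
Reactants: 9 3-methylbut-2-enal (prenal)
Product: 10 (E)-tert-butyl[(3-methylbuta-1,3-dien-1-yl)oxy]dimethylsilane
Conditions: TBSOTf, Et3N, Et2O, 0 °C to rt
Reagents that add atoms: tert-butyldimethylsilyl triflate, CC(C)(C)[Si](C)(C)OS(=O)(=O)C(F)(F)F
Why: Silyl triflate/amine enolisation of prenal through γ-deprotonation gives the (E)-dienol silyl ether (silyl dienolate formation).

**Step 7**
Reactants: 8 Z-enal; 10 dienol silyl ether
Product: 11 (2E,5R,6Z,8R)-8-[(tert-butyldimethylsilyl)oxy]-8-[(4S)-2,2-dimethyl-1,3-dioxolan-4-yl]-5-hydroxy-3,7-dimethylocta-2,6-dienal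
Conditions: N-Ts-L-tryptophan, PhBCl2 (oxazaborolidinone formed first, 1.0 equiv), i-PrOH, EtCN, −78 °C; 10 added slowly
Reagents that add atoms: none
Why: Vinylogous Mukaiyama aldol reaction: the oxazaborolidinone-bound aldehyde is attacked on its Re face by the γ-carbon of the dienol ether, setting C2 (5R) and delivering the E enal (C4=C5) directly.

**Step 8**
Reactants: 11 silyloxy hydroxy enal
Product: 12 (2E,5R,6Z,8R)-8-[(4S)-2,2-dimethyl-1,3-dioxolan-4-yl]-5,8-dihydroxy-3,7-dimethylocta-2,6-dienal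
Conditions: TBAF, AcOH, THF, 0 °C
Reagents that add atoms: none
Why: Buffered fluoride desilylation frees O9 without retro-aldol or damage to the enal.

**Step 9**
Reactants: 12 diol
Product: 13 (2E,5R,6Z,8R)-5,8-bis(acetyloxy)-8-[(4S)-2,2-dimethyl-1,3-dioxolan-4-yl]-3,7-dimethylocta-2,6-dienal
Conditions: Ac2O, pyridine, DMAP (5 mol%), CH2Cl2, 0 °C
Reagents that add atoms: acetic anhydride, CC(=O)OC(C)=O
Why: DMAP-catalysed acetylation installs the two acetates of the target (O2, O9) at once.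

**Step 10**
Reactants: 13 diacetoxy enal
Product: 14 (3S,4E,7R,8Z,10R)-7,10-bis(acetyloxy)-10-[(4S)-2,2-dimethyl-1,3-dioxolan-4-yl]-5,9-dimethyldeca-1,4,8-trien-3-ol
Conditions: (CH2=CH)2Zn (from CH2=CHMgBr, ZnCl2; salts removed with 1,4-dioxane), (−)-DAIB (10 mol%), toluene, −20 °C
Reagents that add atoms: divinylzinc, C=C[Zn]C=C
Why: Amino-alcohol-catalysed enantioselective organozinc addition: vinyl transfer to the Si face of the enal sets C6 (3S) under reagent control while the acetates survive.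

**Step 11**
Reactants: 14 divinyl carbinol; 15 2-(bromomethyl)prop-2-enoic acid
Product: 16 (3S,4E,7R,8Z,10R)-7,10-bis(acetyloxy)-10-[(4S)-2,2-dimethyl-1,3-dioxolan-4-yl]-5,9-dimethyldeca-1,4,8-trien-3-yl 2-(bromomethyl)prop-2-enoate
Conditions: DCC, DMAP (5 mol%), CH2Cl2, −10 to 0 °C
Reagents that add atoms: none
Why: Steglich esterification of the bis-allylic alcohol brings in C11, C12, C13 and the allylic bromide.

**Step 12**
Reactants: 16 acrylate ester
Product: 17 (5R)-3-(bromomethyl)-5-[(1E,4R,5Z,7R)-4,7-bis(acetyloxy)-7-[(4S)-2,2-dimethyl-1,3-dioxolan-4-yl]-2,6-dimethylhepta-1,5-dien-1-yl]furan-2(5H)-one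
Conditions: second-generation Grubbs catalyst RuCl2(=CHPh)(PCy3)(H2IMes) (10 mol%), CH2Cl2 (0.005 M), 40 °C
Reagents that add atoms: none
Why: Ring-closing metathesis of the vinyl group onto the acrylate alkene forms the butenolide; the trisubstituted chain alkenes do not engage.

**Step 13**
Reactants: 17 bromomethyl butenolide acetonide
Product: 19 (5R)-3-(bromomethyl)-5-[(1E,4R,5Z,7R)-4,7-bis(acetyloxy)-2,6-dimethyl-8-oxoocta-1,5-dien-1-yl]furan-2(5H)-one, via diol 18 (not isolated)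
Conditions: H5IO6 (2 equiv), EtOAc, rt; crude aldehyde used at once
Reagents that add atoms: none
Why: Periodic acid hydrolyses the terminal acetonide and cleaves the 1,2-diol in the same pot (Malaprade glycol cleavage), excising the auxiliary carbon and unmasking the C8 aldehyde under mild conditions.

**Step 14 (key step)**
Reactants: 19 bromomethyl butenolide aldehyde
Product: 21 (3aR,4R,5R,6Z,8R,10E,11aR)-4-hydroxy-6,10-dimethyl-3-methylidene-2-oxo-2,3,3a,4,5,8,9,11a-octahydrocyclodeca[b]furan-5,8-diyl diacetate, via allylchromium dichloride 20 (not isolated)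
Conditions: CrCl2 (8 equiv), THF, 0.002 M (slow addition of 19), rt; aqueous work-up
Reagents that add atoms: none
Why: Divalent chromium inserts into the C–Br bond so that C7, the β-carbon of the butenolide and normally an acceptor, becomes a homoenolate-type (d3) donor, and the intramolecular Nozaki–Hiyama allylation of the C8 aldehyde through a chair transition state (E-type γ-terminus, attack anti to the C6 side chain) gives the ten-membered ring, the exo-methylene, and the 6,7-trans/7,8-anti centres C7 and C8.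

**Step 15**
Reactants: 21 hydroxy lactone; 22 (2Z)-2-methylbut-2-enoic acid (angelic acid)
Product: 24 (3aS,4R,5R,6Z,8R,10E,11aR)-5,8-bis(acetyloxy)-6,10-dimethyl-3-methylidene-2-oxo-2,3,3a,4,5,8,9,11a-octahydrocyclodeca[b]furan-4-yl (2Z)-2-methylbut-2-enoate (CNP0499619.1), via mixed anhydride 23 (not isolated)
Conditions: 22, 2,4,6-trichlorobenzoyl chloride, Et3N, toluene, rt; then 21, toluene, 80 °C (no DMAP)
Reagents that add atoms: none
Why: Yamaguchi esterification via the mixed anhydride, run without DMAP so that the angelate does not isomerise to the tiglate; 8-OH is the only free hydroxyl.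

**Compound list**
1 | (4S)-2,2-dimethyl-1,3-dioxolane-4-carbaldehyde | O=C[C@@H]1COC(C)(C)O1 | starting material
2 | methyl prop-2-ynoate | C#CC(=O)OC | starting material
3 | methyl 3-(methylzincio)prop-2-ynoate | COC(=O)C#C[Zn]C | intermediate
4 | methyl (4R)-4-[(4S)-2,2-dimethyl-1,3-dioxolan-4-yl]-4-hydroxybut-2-ynoate | COC(=O)C#C[C@@H](O)[C@@H]1COC(C)(C)O1 | intermediate
5 | methyl (4R)-4-[(tert-butyldimethylsilyl)oxy]-4-[(4S)-2,2-dimethyl-1,3-dioxolan-4-yl]but-2-ynoate | COC(=O)C#C[C@@H](O[Si](C)(C)C(C)(C)C)[C@@H]1COC(C)(C)O1 | intermediate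
6 | methyl (2Z,4R)-4-[(tert-butyldimethylsilyl)oxy]-4-[(4S)-2,2-dimethyl-1,3-dioxolan-4-yl]-3-methylbut-2-enoate | COC(=O)/C=C(/C)[C@@H](O[Si](C)(C)C(C)(C)C)[C@@H]1COC(C)(C)O1 | intermediate
7 | (2Z,4R)-4-[(tert-butyldimethylsilyl)oxy]-4-[(4S)-2,2-dimethyl-1,3-dioxolan-4-yl]-3-methylbut-2-en-1-ol | OC/C=C(/C)[C@@H](O[Si](C)(C)C(C)(C)C)[C@@H]1COC(C)(C)O1 | intermediate
8 | (2Z,4R)-4-[(tert-butyldimethylsilyl)oxy]-4-[(4S)-2,2-dimethyl-1,3-dioxolan-4-yl]-3-methylbut-2-enal | O=C/C=C(/C)[C@@H](O[Si](C)(C)C(C)(C)C)[C@@H]1COC(C)(C)O1 | intermediate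
9 | 3-methylbut-2-enal | CC(C)=CC=O | starting material
10 | (E)-tert-butyl[(3-methylbuta-1,3-dien-1-yl)oxy]dimethylsilane | C=C(C)/C=C/O[Si](C)(C)C(C)(C)C | intermediate
11 | (2E,5R,6Z,8R)-8-[(tert-butyldimethylsilyl)oxy]-8-[(4S)-2,2-dimethyl-1,3-dioxolan-4-yl]-5-hydroxy-3,7-dimethylocta-2,6-dienal | O=C/C=C(\C)C[C@@H](O)/C=C(/C)[C@@H](O[Si](C)(C)C(C)(C)C)[C@@H]1COC(C)(C)O1 | intermediate
12 | (2E,5R,6Z,8R)-8-[(4S)-2,2-dimethyl-1,3-dioxolan-4-yl]-5,8-dihydroxy-3,7-dimethylocta-2,6-dienal | O=C/C=C(\C)C[C@@H](O)/C=C(/C)[C@@H](O)[C@@H]1COC(C)(C)O1 | intermediate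
13 | (2E,5R,6Z,8R)-5,8-bis(acetyloxy)-8-[(4S)-2,2-dimethyl-1,3-dioxolan-4-yl]-3,7-dimethylocta-2,6-dienal | O=C/C=C(\C)C[C@@H](OC(C)=O)/C=C(/C)[C@@H](OC(C)=O)[C@@H]1COC(C)(C)O1 | intermediate
14 | (3S,4E,7R,8Z,10R)-7,10-bis(acetyloxy)-10-[(4S)-2,2-dimethyl-1,3-dioxolan-4-yl]-5,9-dimethyldeca-1,4,8-trien-3-ol | C=C[C@H](O)/C=C(\C)C[C@@H](OC(C)=O)/C=C(/C)[C@@H](OC(C)=O)[C@@H]1COC(C)(C)O1 | intermediate
15 | 2-(bromomethyl)prop-2-enoic acid | C=C(CBr)C(=O)O | starting material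
16 | (3S,4E,7R,8Z,10R)-7,10-bis(acetyloxy)-10-[(4S)-2,2-dimethyl-1,3-dioxolan-4-yl]-5,9-dimethyldeca-1,4,8-trien-3-yl 2-(bromomethyl)prop-2-enoate | C=C(CBr)C(=O)O[C@@H](C=C)/C=C(\C)C[C@@H](OC(C)=O)/C=C(/C)[C@@H](OC(C)=O)[C@@H]1COC(C)(C)O1 | intermediate
17 | (5R)-3-(bromomethyl)-5-[(1E,4R,5Z,7R)-4,7-bis(acetyloxy)-7-[(4S)-2,2-dimethyl-1,3-dioxolan-4-yl]-2,6-dimethylhepta-1,5-dien-1-yl]furan-2(5H)-one | BrCC1=C[C@H](OC1=O)/C=C(\C)C[C@@H](OC(C)=O)/C=C(/C)[C@@H](OC(C)=O)[C@@H]1COC(C)(C)O1 | intermediate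
18 | (5R)-3-(bromomethyl)-5-[(1E,4R,5Z,7R,8S)-4,7-bis(acetyloxy)-8,9-dihydroxy-2,6-dimethylnona-1,5-dien-1-yl]furan-2(5H)-one | BrCC1=C[C@H](OC1=O)/C=C(\C)C[C@@H](OC(C)=O)/C=C(/C)[C@@H](OC(C)=O)[C@@H](O)CO | intermediate
19 | (5R)-3-(bromomethyl)-5-[(1E,4R,5Z,7R)-4,7-bis(acetyloxy)-2,6-dimethyl-8-oxoocta-1,5-dien-1-yl]furan-2(5H)-one | BrCC1=C[C@H](OC1=O)/C=C(\C)C[C@@H](OC(C)=O)/C=C(/C)[C@@H](OC(C)=O)C=O | intermediate
20 | {(5R)-5-[(1E,4R,5Z,7R)-4,7-bis(acetyloxy)-2,6-dimethyl-8-oxoocta-1,5-dien-1-yl]-2-oxo-2,5-dihydrofuran-3-yl}methylchromium dichloride (allyl–CrCl2, trivalent chromium) | Cl[Cr](Cl)CC1=C[C@H](OC1=O)/C=C(\C)C[C@@H](OC(C)=O)/C=C(/C)[C@@H](OC(C)=O)C=O | intermediate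
21 | (3aR,4R,5R,6Z,8R,10E,11aR)-4-hydroxy-6,10-dimethyl-3-methylidene-2-oxo-2,3,3a,4,5,8,9,11a-octahydrocyclodeca[b]furan-5,8-diyl diacetate | C=C1C(=O)O[C@@H]2/C=C(\C)C[C@@H](OC(C)=O)/C=C(/C)[C@@H](OC(C)=O)[C@H](O)[C@@H]12 | intermediate
22 | (2Z)-2-methylbut-2-enoic acid (angelic acid) | C/C=C(/C)C(=O)O | starting material
23 | (2Z)-2-methylbut-2-enoic 2,4,6-trichlorobenzoic anhydride | C/C=C(/C)C(=O)OC(=O)c1c(Cl)cc(Cl)cc1Cl | intermediate
24 | (3aS,4R,5R,6Z,8R,10E,11aR)-5,8-bis(acetyloxy)-6,10-dimethyl-3-methylidene-2-oxo-2,3,3a,4,5,8,9,11a-octahydrocyclodeca[b]furan-4-yl (2Z)-2-methylbut-2-enoate | C=C1C(=O)O[C@@H]2/C=C(\C)C[C@@H](OC(C)=O)/C=C(/C)[C@@H](OC(C)=O)[C@H](OC(=O)/C(C)=C\C)[C@@H]12 | target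

**Step count**
Total: 15 steps. Longest linear sequence: 14 steps (1 to 24 through steps 1–5 and 7–15); step 6 is a one-step side branch.

**Three steps most likely to fail**

Step 14 (ring closure). This ring size has no direct precedent with a butenolide donor. The C9 acetoxy centre is Felkin-mismatched with the C8 configuration that allyl and ring control demand, so the wrong C7/C8 pair or oligomers could form. The chromium alkoxide of 21 could also translactonise or pick up the O9 acetyl group. Fallback, setting out from 16 and returning at 21: the ring is closed by a reductant-free allylboration triggered by release of the aldehyde. Copper-catalysed borylation of 16 (B2pin2, CuCl, KOAc, DMF; the allyl unit is symmetric, so SN2 and SN2′ give the same product) gives the 2-(borylmethyl)acrylate ester F1. Ring-closing metathesis as in step 12 gives the 3-(pinacolborylmethyl)butenolide F2. H5IO6 in EtOAc gives, through the diol F3, the boryl aldehyde F4. Heating F4 in toluene (80 °C, 0.002 M) closes the ring through the tighter boron chair (same E-type γ-terminus, hence the same 7,8-anti sense) and gives 21 after aqueous NaHCO3.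

Step 7 (vinylogous aldol). Product 11 is itself a β,β-disubstituted enal of similar reactivity to acceptor 8, so over-addition and modest facial control are possible. Fallback, setting out from 8 and returning at 11: use an amide dienolate whose adduct is not an acceptor. 4-(3-Methylbut-2-enoyl)morpholine F5 (from 3-methylbut-2-enoyl chloride and morpholine) is converted with lithium diisopropylamide and TBSCl into its N,O-ketene acetal F6. F6 adds through its γ-carbon to 8 under SiCl4 with a chiral bisphosphoramide catalyst (CH2Cl2, −78 °C) to give the morpholine amide F7. Reduction of F7 with i-Bu2AlH at −78 °C stops at the aldehyde and gives 11.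

Step 10 (asymmetric vinylation). Divinylzinc must be salt-free, and the hindered enal may give modest selectivity at C6. Fallback, setting out from 13 and returning at 14: alkynylation then semihydrogenation. Zinc–ProPhenol alkynylation of 13 with trimethylsilylacetylene (Me2Zn, toluene, 0 °C) gives the silyl propargylic alcohol F8. TBAF/AcOH gives the terminal propargylic alcohol F9. Hydrogenation over Lindlar catalyst (Pd/CaCO3 poisoned with Pb(OAc)2, quinoline, H2) gives 14.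

**Further compounds**
F1 | step 14 | (3S,4E,7R,8Z,10R)-7,10-bis(acetyloxy)-10-[(4S)-2,2-dimethyl-1,3-dioxolan-4-yl]-5,9-dimethyldeca-1,4,8-trien-3-yl 2-[(4,4,5,5-tetramethyl-1,3,2-dioxaborolan-2-yl)methyl]prop-2-enoate | C=C(CB1OC(C)(C)C(C)(C)O1)C(=O)O[C@@H](C=C)/C=C(\C)C[C@@H](OC(C)=O)/C=C(/C)[C@@H](OC(C)=O)[C@@H]1COC(C)(C)O1
F2 | step 14 | (5R)-5-[(1E,4R,5Z,7R)-4,7-bis(acetyloxy)-7-[(4S)-2,2-dimethyl-1,3-dioxolan-4-yl]-2,6-dimethylhepta-1,5-dien-1-yl]-3-[(4,4,5,5-tetramethyl-1,3,2-dioxaborolan-2-yl)methyl]furan-2(5H)-one | CC1(C)OB(CC2=C[C@H](OC2=O)/C=C(\C)C[C@@H](OC(C)=O)/C=C(/C)[C@@H](OC(C)=O)[C@@H]3COC(C)(C)O3)OC1(C)C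
F3 | step 14 | (5R)-5-[(1E,4R,5Z,7R,8S)-4,7-bis(acetyloxy)-8,9-dihydroxy-2,6-dimethylnona-1,5-dien-1-yl]-3-[(4,4,5,5-tetramethyl-1,3,2-dioxaborolan-2-yl)methyl]furan-2(5H)-one | CC1(C)OB(CC2=C[C@H](OC2=O)/C=C(\C)C[C@@H](OC(C)=O)/C=C(/C)[C@@H](OC(C)=O)[C@@H](O)CO)OC1(C)C
F4 | step 14 | (5R)-5-[(1E,4R,5Z,7R)-4,7-bis(acetyloxy)-2,6-dimethyl-8-oxoocta-1,5-dien-1-yl]-3-[(4,4,5,5-tetramethyl-1,3,2-dioxaborolan-2-yl)methyl]furan-2(5H)-one | CC1(C)OB(CC2=C[C@H](OC2=O)/C=C(\C)C[C@@H](OC(C)=O)/C=C(/C)[C@@H](OC(C)=O)C=O)OC1(C)C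
F5 | step 7 | 4-(3-methylbut-2-enoyl)morpholine | CC(C)=CC(=O)N1CCOCC1
F6 | step 7 | tert-butyl{[(1Z)-3-methyl-1-(morpholin-4-yl)buta-1,3-dien-1-yl]oxy}dimethylsilane | C=C(C)/C=C(\O[Si](C)(C)C(C)(C)C)N1CCOCC1
F7 | step 7 | (2E,5R,6Z,8R)-8-[(tert-butyldimethylsilyl)oxy]-8-[(4S)-2,2-dimethyl-1,3-dioxolan-4-yl]-5-hydroxy-3,7-dimethyl-1-(morpholin-4-yl)octa-2,6-dien-1-one | O=C(/C=C(\C)C[C@@H](O)/C=C(/C)[C@@H](O[Si](C)(C)C(C)(C)C)[C@@H]1COC(C)(C)O1)N1CCOCC1
F8 | step 10 | (3R,4E,7R,8Z,10R)-7,10-bis(acetyloxy)-10-[(4S)-2,2-dimethyl-1,3-dioxolan-4-yl]-5,9-dimethyl-1-(trimethylsilyl)deca-4,8-dien-1-yn-3-ol | C[Si](C)(C)C#C[C@H](O)/C=C(\C)C[C@@H](OC(C)=O)/C=C(/C)[C@@H](OC(C)=O)[C@@H]1COC(C)(C)O1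
F9 | step 10 | (3R,4E,7R,8Z,10R)-7,10-bis(acetyloxy)-10-[(4S)-2,2-dimethyl-1,3-dioxolan-4-yl]-5,9-dimethyldeca-4,8-dien-1-yn-3-ol | C#C[C@H](O)/C=C(\C)C[C@@H](OC(C)=O)/C=C(/C)[C@@H](OC(C)=O)[C@@H]1COC(C)(C)O1
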